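**Plan**

- Retrosynthesis: the four MOM acetals are cut first. Then, in one stroke, the C2–C3 and O1–C8a bonds of the pyranone are cut. This gives B-ring aldehyde 12, whose C=O becomes C2–O1, and silyl enol ether 9 of a 2-fluoroacetophenone. Further back, the C8 prenyl group is cut (Claisen–Cope), then the acetyl group (Friedel–Crafts) and the B-ring prenyl group (Stille).
- Forward: rings A and B are bought as 5-fluororesorcinol and 3-bromo-4,5-dihydroxybenzaldehyde. The heterocyclic C ring is formed last, in step 9.
- Enabling feature: the C4 ketone. Its α-carbon C3 is the enolate carbon. The ring carbon C8a ortho to it has O5 and O7 both meta, so once it carries fluorine it accepts the aldolate oxygen by SNAr.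
- Stereochemistry: C2 is (S) and is the only stereocentre. It is set in step 9 by a chiral quaternary ammonium cation (ion pair), and no later step touches it.

Key step: step 9

The pseudoenantiomer of the cinchona salt in step 9 is chosen so that the ion pair favours Si-face addition to the aldehyde, which gives (S).

**Route**

Step 1
Reactants: 1 5-fluorobenzene-1,3-diol
Product: 2 1-(2-fluoro-4,6-dihydroxyphenyl)ethan-1-one
Conditions: AcOH, BF3·OEt2, 85 °C; then aq. NaOAc
Reagents that add atoms: acetic acid, CC(=O)O
Why: Friedel–Crafts C-acylation of a resorcinol should go to the position ortho to one OH and para to the other (next to F) rather than to the doubly flanked position between the hydroxyls, and the BF2 chelate of the product resists a second acylation.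

Step 2
Reactants: 2 1-(2-fluoro-4,6-dihydroxyphenyl)ethan-1-one
Product: 3 1-[2-fluoro-6-hydroxy-4-(methoxymethoxy)phenyl]ethan-1-one
Conditions: MOMCl (1.05 equiv), K2CO3, acetone, 0 °C to rt
Reagents that add atoms: chloromethyl methyl ether, COCCl
Why: Williamson-type acetalisation should select the free para-hydroxyl, because the ortho-hydroxyl is held in a hydrogen bond to the ketone and is much less nucleophilic.

Step 3
Reactants: 3 1-[2-fluoro-6-hydroxy-4-(methoxymethoxy)phenyl]ethan-1-one
Product: 4 1-[2-fluoro-4-(methoxymethoxy)-6-(3-methylbut-2-en-1-yloxy)phenyl]ethan-1-one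
Conditions: prenyl bromide, K2CO3, acetone, reflux
Reagents that add atoms: 1-bromo-3-methylbut-2-ene, CC(C)=CCBr
Why: Williamson O-alkylation of the remaining chelated phenol with a reactive allylic bromide is standard for 2-hydroxyacetophenones and should leave the mono-activated aryl fluoride untouched under carbonate conditions.

Step 4
Reactants: 4 1-[2-fluoro-4-(methoxymethoxy)-6-(3-methylbut-2-en-1-yloxy)phenyl]ethan-1-one
Product: 7 1-[2-fluoro-6-hydroxy-4-(methoxymethoxy)-3-(3-methylbut-2-en-1-yl)phenyl]ethan-1-one, via ortho-dienone 5 (not isolated), via para-dienone 6 (not isolated)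
Conditions: Eu(fod)3 (10 mol%), CHCl3, 60 °C
Reagents that add atoms: none
Why: A Eu(III)-chelated aromatic Claisen rearrangement should give the congested 1,1-dimethylallyl dienone 5, which should relay the allyl group by a Cope shift to the para carbon (6) and tautomerise, as known for 2-prenyloxyacetophenones and 5-O-prenylflavanones (para-Claisen–Cope), the two allyl inversions returning the linear prenyl group between F and OMOM.

Step 5
Reactants: 7 1-[2-fluoro-6-hydroxy-4-(methoxymethoxy)-3-(3-methylbut-2-en-1-yl)phenyl]ethan-1-one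
Product: 8 1-[2-fluoro-4,6-bis(methoxymethoxy)-3-(3-methylbut-2-en-1-yl)phenyl]ethan-1-one
Conditions: NaH (1.1 equiv), MOMCl, DMF, 0 °C to rt
Reagents that add atoms: chloromethyl methyl ether, COCCl
Why: The chelated phenol needs full deprotonation for Williamson-type acetalisation, and the phenoxide should form and react well before the methyl ketone is enolised.

Step 6
Reactants: 8 1-[2-fluoro-4,6-bis(methoxymethoxy)-3-(3-methylbut-2-en-1-yl)phenyl]ethan-1-one
Product: 9 {1-[2-fluoro-4,6-bis(methoxymethoxy)-3-(3-methylbut-2-en-1-yl)phenyl]ethenyloxy}trimethylsilane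
Conditions: LiHMDS, THF, −78 °C; TMSCl; non-aqueous work-up (pentane, filtration), used crude
Reagents that add atoms: chlorotrimethylsilane, C[Si](C)(C)Cl
Why: Kinetic enolisation of the methyl ketone and O-silylation is routine, LiHMDS being too weak to metalate the ring, and silyl triflates are avoided because they attack MOM acetals.

Step 7
Reactants: 10 3-bromo-4,5-dihydroxybenzaldehyde
Product: 11 3-bromo-4,5-bis(methoxymethoxy)benzaldehyde
Conditions: MOMCl (2.5 equiv), K2CO3, acetone, 50 °C
Reagents that add atoms: chloromethyl methyl ether, COCCl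
Why: Double Williamson-type acetalisation of a catechol under carbonate conditions is standard and the aldehyde is inert to it.

Step 8
Reactants: 11 3-bromo-4,5-bis(methoxymethoxy)benzaldehyde
Product: 12 3,4-bis(methoxymethoxy)-5-(3-methylbut-2-en-1-yl)benzaldehyde
Conditions: tributyl(prenyl)stannane, Pd(PPh3)4 (5 mol%), DMF, 90 °C
Reagents that add atoms: tributyl(3-methylbut-2-en-1-yl)stannane, CCCC[Sn](CCCC)(CCCC)CC=C(C)C
Why: Stille coupling of the aryl bromide with the prenylstannane should give the linear prenyl arene by reductive elimination at the less substituted allyl terminus, and the aldehyde needs no protection under these neutral conditions.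

Step 9
Reactants: 9 {1-[2-fluoro-4,6-bis(methoxymethoxy)-3-(3-methylbut-2-en-1-yl)phenyl]ethenyloxy}trimethylsilane (1.2 equiv); 12 3,4-bis(methoxymethoxy)-5-(3-methylbut-2-en-1-yl)benzaldehyde
Product: 15 (2S)-2-[3,4-bis(methoxymethoxy)-5-(3-methylbut-2-en-1-yl)phenyl]-5,7-bis(methoxymethoxy)-8-(3-methylbut-2-en-1-yl)-2,3-dihydro-4H-chromen-4-one, via ammonium enolate 13 (not isolated), via (S)-aldolate 14 (not isolated)
Conditions: O-allyl-N-(9-anthracenylmethyl)cinchoninium or -cinchonidinium bifluoride (10 mol%, one pseudoenantiomer, chosen for the 2S configuration), toluene/THF, −40 to 0 °C; AcOH quench at full conversion of 12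
Reagents that add atoms: none
Why: Proposed new method: fluoride from the catalyst desilylates 9 to the chiral ammonium enolate 13, which should add to the Si face of aldehyde 12 inside the ion pair to give (S)-aldolate 14; its alkoxide oxygen then attacks the fluorine-bearing ring carbon ortho to the ketone (the future C8a) and expels fluoride, which returns as the ammonium fluoride to desilylate the next molecule of 9, so the nucleofuge of the ring closure is the chain carrier and no stoichiometric base is present. The closest known reaction types are the chiral quaternary ammonium fluoride- or bifluoride-catalysed Mukaiyama aldol addition, the ammonium phenoxide-catalysed addition/lactonisation of silyl nucleophiles in which the expelled phenoxide is the relay, and tandem addition–SNAr annulations of 2-fluoroaryl ketones. The pyranone ring closes by 6-endo-trig addition of oxygen to C8a of the C8a=C4a–C4=O unit (Meisenheimer enolate resting on the C4 carbonyl) followed by loss of fluoride, so that overall the step is a formal hetero-[4+2] between the C=O of 12 and a 1-fluoro-3-siloxydiene embedded in the arene. C2 is the only new stereocentre and is controlled by the cinchona-derived cation, either in the C–C bond formation or, if the aldolate reverts by retro-aldol, in the irreversible ring closure of the equilibrating aldolates, which would make the step stereoconvergent. The step needs ring closure to outrun retro-aldol, dehydration and silyl transfer, which the ortho-carbonyl activation with both A-ring oxygens meta to C8a and the six-membered transition state should secure (a silylated aldol is reopened by the relayed fluoride and funnels to the same product), and it needs 15 to resist E1cB ring opening, which the low temperature and the excess of 9 that traps free fluoride at silicon should secure.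

Step 10
Reactants: 15 (2S)-2-[3,4-bis(methoxymethoxy)-5-(3-methylbut-2-en-1-yl)phenyl]-5,7-bis(methoxymethoxy)-8-(3-methylbut-2-en-1-yl)-2,3-dihydro-4H-chromen-4-one
Product: 16 (2S)-2-[3,4-dihydroxy-5-(3-methylbut-2-en-1-yl)phenyl]-5,7-dihydroxy-8-(3-methylbut-2-en-1-yl)-2,3-dihydro-4H-chromen-4-one
Conditions: 3 M aq. HCl, MeOH, 40 °C, stopped at full conversion
Reagents that add atoms: none
Why: Acid-catalysed acetal exchange with methanol removes all four MOM groups under conditions used for prenylated flavanones, and C2 is not epimerised because the acid does not open the chelated 5-hydroxychromanone.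

**Compound list**

1 | 5-fluorobenzene-1,3-diol | Oc1cc(O)cc(F)c1 | starting material
2 | 1-(2-fluoro-4,6-dihydroxyphenyl)ethan-1-one | CC(=O)c1c(O)cc(O)cc1F | intermediate
3 | 1-[2-fluoro-6-hydroxy-4-(methoxymethoxy)phenyl]ethan-1-one | CC(=O)c1c(O)cc(OCOC)cc1F | intermediate
4 | 1-[2-fluoro-4-(methoxymethoxy)-6-(3-methylbut-2-en-1-yloxy)phenyl]ethan-1-one | CC(=O)c1c(OCC=C(C)C)cc(OCOC)cc1F | intermediate
5 | ortho-dienone: 2-acetyl-3-fluoro-5-(methoxymethoxy)-6-(2-methylbut-3-en-2-yl)cyclohexa-2,4-dien-1-one (racemic, transient) | CC(=O)C1=C(F)C=C(OCOC)C(C(C)(C)C=C)C1=O | intermediate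
6 | para-dienone: 2-acetyl-3-fluoro-5-(methoxymethoxy)-4-(3-methylbut-2-en-1-yl)cyclohexa-2,5-dien-1-one (racemic, transient) | CC(=O)C1=C(F)C(CC=C(C)C)C(OCOC)=CC1=O | intermediate
7 | 1-[2-fluoro-6-hydroxy-4-(methoxymethoxy)-3-(3-methylbut-2-en-1-yl)phenyl]ethan-1-one | CC(=O)c1c(O)cc(OCOC)c(CC=C(C)C)c1F | intermediate
8 | 1-[2-fluoro-4,6-bis(methoxymethoxy)-3-(3-methylbut-2-en-1-yl)phenyl]ethan-1-one | CC(=O)c1c(OCOC)cc(OCOC)c(CC=C(C)C)c1F | intermediate
9 | {1-[2-fluoro-4,6-bis(methoxymethoxy)-3-(3-methylbut-2-en-1-yl)phenyl]ethenyloxy}trimethylsilane | C=C(O[Si](C)(C)C)c1c(OCOC)cc(OCOC)c(CC=C(C)C)c1F | intermediate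
10 | 3-bromo-4,5-dihydroxybenzaldehyde | O=Cc1cc(O)c(O)c(Br)c1 | starting material
11 | 3-bromo-4,5-bis(methoxymethoxy)benzaldehyde | O=Cc1cc(OCOC)c(OCOC)c(Br)c1 | intermediate
12 | 3,4-bis(methoxymethoxy)-5-(3-methylbut-2-en-1-yl)benzaldehyde | O=Cc1cc(OCOC)c(OCOC)c(CC=C(C)C)c1 | intermediate
13 | ammonium enolate of ketone 8 (anion shown; counter-ion is the catalyst cation) | C=C([O-])c1c(OCOC)cc(OCOC)c(CC=C(C)C)c1F | intermediate
14 | (S)-aldolate: (1S)-1-[3,4-bis(methoxymethoxy)-5-(3-methylbut-2-en-1-yl)phenyl]-3-[2-fluoro-4,6-bis(methoxymethoxy)-3-(3-methylbut-2-en-1-yl)phenyl]-3-oxopropan-1-olate (counter-ion is the catalyst cation) | [O-][C@@H](CC(=O)c1c(OCOC)cc(OCOC)c(CC=C(C)C)c1F)c1cc(OCOC)c(OCOC)c(CC=C(C)C)c1 | intermediate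
15 | (2S)-2-[3,4-bis(methoxymethoxy)-5-(3-methylbut-2-en-1-yl)phenyl]-5,7-bis(methoxymethoxy)-8-(3-methylbut-2-en-1-yl)-2,3-dihydro-4H-chromen-4-one | CC(C)=CCc1cc([C@@H]2CC(=O)c3c(OCOC)cc(OCOC)c(CC=C(C)C)c3O2)cc(OCOC)c1OCOC | intermediate
16 | (2S)-2-[3,4-dihydroxy-5-(3-methylbut-2-en-1-yl)phenyl]-5,7-dihydroxy-8-(3-methylbut-2-en-1-yl)-2,3-dihydro-4H-chromen-4-one | CC(C)=CCc1cc([C@@H]2CC(=O)c3c(O)cc(O)c(CC=C(C)C)c3O2)cc(O)c1O | target

**Count**

Total steps: 10. Longest linear sequence: 8 (steps 1–6, 9, 10).

**Steps most likely to fail**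

Step 9 (Proposed new method). The fluoride relay may stall, or the enantiomeric purity may erode through reversible aldol addition, weak ion-pair induction, or base-induced E1cB opening of the product. Fallback with known chemistry, from 9 and 12: a Lewis-base-activated SiCl4 Mukaiyama aldol addition (SiCl4, chiral binaphthyldiamine-derived bisphosphoramide 5 mol%, i-Pr2NEt, CH2Cl2, −78 °C, buffered KF/NaHCO3 work-up; the catalyst enantiomer that gives Si-face addition) should give (3S)-3-[3,4-bis(methoxymethoxy)-5-(3-methylbut-2-en-1-yl)phenyl]-1-[2-fluoro-4,6-bis(methoxymethoxy)-3-(3-methylbut-2-en-1-yl)phenyl]-3-hydroxypropan-1-one F1. Its ring is then closed in a separate intramolecular SNAr of the alkoxide (NaH 1.05 equiv, THF, 0 °C, short contact) to rejoin the route at 15.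

Step 4. The ortho-dienone may tautomerise before the Cope shift, which would leave the allyl group, in its 1,1-dimethylallyl form, on the carbon between the two oxygens. Fallback, from 3: protection of the chelated phenol (NaH, MOMCl, DMF) should give 1-[2-fluoro-4,6-bis(methoxymethoxy)phenyl]ethan-1-one F2. Electrophilic bromination (NBS, MeCN, 0 °C) is expected at the less hindered activated position, flanked by F and OMOM, to give 1-[3-bromo-2-fluoro-4,6-bis(methoxymethoxy)phenyl]ethan-1-one F3. Stille coupling with tributyl(prenyl)stannane (Pd(PPh3)4, DMF, 90 °C) then rejoins the route at 8.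

Step 10. Protonation of the prenyl alkenes may compete with acetal cleavage and lead to cyclisation onto the neighbouring phenols (dimethylchroman formation), and prolonged acid may erode C2. Fallback, from 15: aprotic acetal exchange with TMSOTf/2,2'-bipyridyl (CH2Cl2, 0 °C) should convert the aryl MOM ethers through bipyridinium salts into (2S)-2-[3,4-bis(trimethylsilyloxy)-5-(3-methylbut-2-en-1-yl)phenyl]-5,7-bis(trimethylsilyloxy)-8-(3-methylbut-2-en-1-yl)-2,3-dihydro-4H-chromen-4-one F4. Hydrolysis of F4 with water at neutral pH gives 16 without a Brønsted acid ever meeting the alkenes.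

**Further compounds**

F1 | step 9 | (3S)-3-[3,4-bis(methoxymethoxy)-5-(3-methylbut-2-en-1-yl)phenyl]-1-[2-fluoro-4,6-bis(methoxymethoxy)-3-(3-methylbut-2-en-1-yl)phenyl]-3-hydroxypropan-1-one | O[C@@H](CC(=O)c1c(OCOC)cc(OCOC)c(CC=C(C)C)c1F)c1cc(OCOC)c(OCOC)c(CC=C(C)C)c1
F2 | step 4 | 1-[2-fluoro-4,6-bis(methoxymethoxy)phenyl]ethan-1-one | CC(=O)c1c(OCOC)cc(OCOC)cc1F
F3 | step 4 | 1-[3-bromo-2-fluoro-4,6-bis(methoxymethoxy)phenyl]ethan-1-one | CC(=O)c1c(OCOC)cc(OCOC)c(Br)c1F
F4 | step 10 | (2S)-2-[3,4-bis(trimethylsilyloxy)-5-(3-methylbut-2-en-1-yl)phenyl]-5,7-bis(trimethylsilyloxy)-8-(3-methylbut-2-en-1-yl)-2,3-dihydro-4H-chromen-4-one | CC(C)=CCc1cc([C@@H]2CC(=O)c3c(O[Si](C)(C)C)cc(O[Si](C)(C)C)c(CC=C(C)C)c3O2)cc(O[Si](C)(C)C)c1O[Si](C)(C)C
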